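**Retrosynthetic overview**

1. Sideroxylonal A is opened at the pyran O1–C2 bond. That bond is made last, by intramolecular oxa-Michael addition of a phenol OH to an open-chain ortho-quinone methide (key step, C–O bond, sets C2 and C3 from the fixed C4).
2. The quinone methide comes from 2,4-diformylphloroglucinol and the C2 aldehyde of a (4S)-lactol, by Knoevenagel condensation in the same flask.
3. The lactol comes from 2,4-diformylphloroglucinol and two molecules of isovaleraldehyde, by an aminocatalytic Knoevenagel/enamine Michael domino that sets C4.
4. 2,4-Diformylphloroglucinol comes from phloroglucinol by Vilsmeier–Haack formylation.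
5. Ring order: both benzene rings are bought as phloroglucinol; the pyran is the only ring built and is closed in the last step.

Assumption: lactol 7 is carried forward as its mixture of anomers, and the catalyst (R)-α,α-diphenylprolinol trimethylsilyl ether is bought.

**Route**

Step 1
Reactants: 1 phloroglucinol
Product: 3 2,4-diformylphloroglucinol, via bis-iminium salt 2 (not isolated)
Conditions: POCl3 (2.2 equiv), DMF (2.2 equiv), 1,4-dioxane, 0 °C to rt; then H2O, rt
Reagents that add atoms: N,N-dimethylformamide CN(C)C=O (the two formyl carbons); water O (the two carbonyl oxygens)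
Why: Vilsmeier–Haack formylation: the chloroiminium ion substitutes the very electron-rich ring twice, each iminium group deactivates the ring so 2.2 equiv stops before the third substitution, and water hydrolyses 2 to the dialdehyde; no stereocentre is formed.

Step 2
Reactants: 3 2,4-diformylphloroglucinol; 4 isovaleraldehyde (3 equiv; two molecules are built in)
Product: 7 lactol (3S,4S)-2,5,7-trihydroxy-4-(2-methylpropyl)-3-(propan-2-yl)-3,4-dihydro-2H-chromene-6,8-dicarbaldehyde, via enamine 5 (not isolated), via ortho-quinone methide 6 (not isolated)
Conditions: (R)-α,α-diphenylprolinol trimethylsilyl ether (20 mol%), MeCN, rt, 48 h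
Reagents that add atoms: none
Why: Proposed new method: a three-component aminocatalytic Knoevenagel/Michael/hemiacetalisation domino in which one secondary amine does both jobs: 3, a cyclic vinylogous 1,3-dicarbonyl acid comparable to dimedone or 4-hydroxycoumarin, condenses with 4 at its only free ring carbon (Mannich addition to the iminium ion, then loss of the amine) to give 6, while a second molecule of 4 forms (E)-enamine 5, which adds to the exocyclic carbon of 6 through a synclinal, endo-type transition state on the enamine face left open by the diphenyl(silyloxy)methyl group, so that C4 is set as S (C3 comes out S, trans to isobutyl, and is reset in step 3), after which hydrolysis and ring closure give 7; the closest known reaction types are diarylprolinol silyl ether-catalysed Michael additions of aldehydes to nitroalkenes and to quinone methides released from sulfone precursors, and amine-catalysed Knoevenagel generation of quinone methides from formylphloroglucinols and aldehydes.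

Step 3
Reactants: 7 lactol (3S,4S)-2,5,7-trihydroxy-4-(2-methylpropyl)-3-(propan-2-yl)-3,4-dihydro-2H-chromene-6,8-dicarbaldehyde; 3 2,4-diformylphloroglucinol (1.1 equiv)
Product: 10 sideroxylonal A, via quinone methide 8 (not isolated), via hydroxystyrene tautomer 9 (not isolated)
Conditions: pyrrolidine (20 mol%), AcOH (40 mol%), MeCN, 4 Å MS, 45 °C, 24 h
Reagents that add atoms: none
Why: Proposed new method: a dynamic, stereoconvergent Knoevenagel/oxa-Michael annulation: pyrrolidinium acetate opens 7 as its iminium ion, the free ring carbon of 3 adds and the amine is lost to give quinone methide 8, whose C3 centre is erased and reset through hydroxystyrene tautomer 9 (and through the enamine before condensation), and the phenol on the C4-bearing ring then closes the pyran by 6-exo-trig oxa-Michael addition (the O1–C2 bond) through the chair-like transition state that keeps isobutyl pseudo-axial (avoiding peri strain against the C5–OH) and isopropyl and aryl equatorial, so the fixed 4S centre dictates 3R and 2R, the reversibility of the ring closure letting wrong C2/C3 isomers drain to the same product; the closest known reaction types are Knoevenagel/quinone methide cascades of 3 with aldehydes, oxa-Michael additions of phenols to ortho-quinone methides and the acid-catalysed dimerisation of ortho-hydroxystyrenes to 2-arylchromans.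

**Compound list**

1 | phloroglucinol (benzene-1,3,5-triol) | Oc1cc(O)cc(O)c1 | starting material
2 | bis-iminium salt: [(2,4,6-trihydroxy-1,3-phenylene)dimethylidene]bis(dimethylammonium) dichloride, not isolated | C[N+](C)=Cc1c(O)cc(O)c(C=[N+](C)C)c1O.[Cl-].[Cl-] | intermediate
3 | 2,4-diformylphloroglucinol (2,4,6-trihydroxybenzene-1,3-dicarbaldehyde) | O=Cc1c(O)cc(O)c(C=O)c1O | intermediate
4 | isovaleraldehyde (3-methylbutanal) | CC(C)CC=O | starting material
5 | enamine of 4 and the catalyst: (R)-2-[diphenyl(trimethylsilyloxy)methyl]-1-[(E)-3-methylbut-1-en-1-yl]pyrrolidine, not isolated | CC(C)/C=C/N1CCC[C@@H]1C(c1ccccc1)(c1ccccc1)O[Si](C)(C)C | intermediate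
6 | ortho-quinone methide: 2,4-dihydroxy-5-(3-methylbutylidene)-6-oxocyclohexa-1,3-diene-1,3-dicarbaldehyde (either alkene geometry), not isolated | O=C1C(=CCC(C)C)C(O)=C(C=O)C(O)=C1C=O | intermediate
7 | lactol: (3S,4S)-2,5,7-trihydroxy-4-(2-methylpropyl)-3-(propan-2-yl)-3,4-dihydro-2H-chromene-6,8-dicarbaldehyde (3,4-trans; both anomers at C2) | CC(C)C[C@@H]1c2c(O)c(C=O)c(O)c(C=O)c2OC(O)[C@H]1C(C)C | intermediate
8 | open-chain quinone methide (chroman numbering): C2 is the exocyclic =CH on C5 of a 2,4-dihydroxy-6-oxocyclohexa-1,3-diene-1,3-dicarbaldehyde ring; C3 carries isopropyl (configuration mobile); C4 (S) carries isobutyl and the 3,5-diformyl-2,4,6-trihydroxyphenyl ring; not isolated | CC(C)C[C@H](c1c(O)c(C=O)c(O)c(C=O)c1O)C(C(C)C)C=C1C(=O)C(C=O)=C(O)C(C=O)=C1O | intermediate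
9 | hydroxystyrene tautomer of 8: 5,5'-[(3S)-5-methyl-2-(propan-2-yl)hex-1-ene-1,3-diyl]bis(2,4,6-trihydroxybenzene-1,3-dicarbaldehyde) (either alkene geometry), not isolated | CC(C)C[C@H](c1c(O)c(C=O)c(O)c(C=O)c1O)C(C(C)C)=Cc1c(O)c(C=O)c(O)c(C=O)c1O | intermediate
10 | sideroxylonal A: (2R,3R,4S)-2-(3,5-diformyl-2,4,6-trihydroxyphenyl)-5,7-dihydroxy-4-(2-methylpropyl)-3-(propan-2-yl)-3,4-dihydro-2H-chromene-6,8-dicarbaldehyde | CC(C)C[C@@H]1c2c(O)c(C=O)c(O)c(C=O)c2O[C@@H](c2c(O)c(C=O)c(O)c(C=O)c2O)[C@@H]1C(C)C | target

**Step count and risks**

Total step count: 3. Longest linear sequence: 3 steps (1 → 3 → 7 → 10); compound 3 is used in steps 2 and 3. No protecting groups or redox adjustments are needed because every carbon enters at its final oxidation level.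

The three steps most likely to fail:

Step 3 (proposed new method). The risks are incomplete stereoconvergence (C3 of the trans-lactol not equilibrating, which would give the 2S,3S,4S isomer), loss of C4 purity by retro-Michael fragmentation of 8, and capture of 8 by a second molecule of 3. The fallback uses known chemistry, sets out from 7 and comes back at 10. Lactol 7 is dehydrated with TsOH·H2O (5 mol%) in toluene at 80 °C with azeotropic removal of water to the enol ether (4S)-5,7-dihydroxy-4-(2-methylpropyl)-3-(propan-2-yl)-4H-chromene-6,8-dicarbaldehyde F1, in which C3 is trigonal. F1 and 3 are then treated with TfOH (5 mol%) in MeCN at −20 °C, the established acid-mediated hydroarylation of a cyclic enol ether (Friedel–Crafts C-arylation of the oxocarbenium ion). Protonation at C3 anti to the pseudo-axial isobutyl group sets 3R, and the free ring carbon of 3 adds to C2 trans to isopropyl to set 2R, giving 10. This replaces the equilibrating C–O closure by a kinetic protonation and a C–C arylation on a pre-formed pyran.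

Step 2 (proposed new method). The risks are a slow Knoevenagel half with the bulky amine, and leakage of 6 into its hydroxystyrene tautomer and racemic dimers or into a diarylalkane with 3. In addition, because C3 is reset later, the minor C4-epimeric diastereomer of 7 becomes the wrong enantiomer of 10, so it must be removed from 7 by chromatography or crystallisation. The fallback uses known chemistry, sets out from 3 and 4 and comes back at 7. Compounds 3 and 4 are condensed with 4-MeC6H4SO2Na in HCO2H/H2O at rt to the stable, racemic sulfone 2,4,6-trihydroxy-5-[3-methyl-1-(4-methylbenzenesulfonyl)butyl]benzene-1,3-dicarbaldehyde F2. F2 and 4 (2 equiv) are then stirred with the same (R)-catalyst (20 mol%) and NaHCO3 in CH2Cl2 at rt. Base-induced loss of sulfinate releases 6 slowly and at low concentration, and enamine 5 traps it to give 7. This swaps the in-flask Knoevenagel generation for an isolated quinone methide precursor, at the cost of one step.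

Step 1. The risk is a mixture of mono-, di- and triformylated phloroglucinols that is hard to separate. The fallback sets out from 1 and comes back at 3. Compound 1 is methylated (Me2SO4, K2CO3, acetone, reflux) to 1,3,5-trimethoxybenzene F3. Rieche formylation (Cl2CHOMe, TiCl4, CH2Cl2, 0 °C) stops cleanly at 2,4,6-trimethoxybenzene-1,3-dicarbaldehyde F4, which is easy to purify. BBr3 (CH2Cl2, −78 °C to rt) then removes the three methyl ethers, all of which lie ortho to a formyl group, to give 3.

**Further compounds**

F1 | step 3 | (4S)-5,7-dihydroxy-4-(2-methylpropyl)-3-(propan-2-yl)-4H-chromene-6,8-dicarbaldehyde | CC(C)C[C@@H]1c2c(O)c(C=O)c(O)c(C=O)c2OC=C1C(C)C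
F2 | step 2 | 2,4,6-trihydroxy-5-[3-methyl-1-(4-methylbenzenesulfonyl)butyl]benzene-1,3-dicarbaldehyde (racemic) | CC(C)CC(c1c(O)c(C=O)c(O)c(C=O)c1O)S(=O)(=O)c1ccc(C)cc1
F3 | step 1 | 1,3,5-trimethoxybenzene | COc1cc(OC)cc(OC)c1
F4 | step 1 | 2,4,6-trimethoxybenzene-1,3-dicarbaldehyde | COc1cc(OC)c(C=O)c(OC)c1C=O
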